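(The runs come from a simulation from invented constants, noise included.)

At the last reading of the midnight run, 10.0 min, target stands at 11.6% of the substrate charged, and that makes 3.98 turnovers of the catalyst charged. The winter run gives 3.60 turnovers at 10.0 min, with a catalyst charge smaller by a factor 2.23, so the late rate goes with the catalyst charged.

| setting | winter | midnight | flask |
|---|---|---|---|
| substrate | 0.72 M | 0.72 M | 0.72 M |
| reagent | 0.36 M | 0.36 M | 0.360 M |
| free catalyst | 9.4 mM | 21 mM | 14 mM |
| remark | run made earlier | run made earlier |  |

- winter (time / min: target / %, substrate / %): 1.50: 0.4, 68.7; 3.00: 1.1, 51.6; 5.00: 1.9, 38.7; 6.00: 3.0, 32.4; 8.00: 5.4, 27.7; 10.0: 4.7, 23.1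
- midnight (time / min: target / %, substrate / %): 0.667: 0, 81.8; 2.00: 3.1, 59.7; 3.00: 4.8, 51.3; 5.00: 6.0, 36.2; 6.00: 7.8, 31.6; 10.0: 11.6, 20.6

(scatter of a reading: 1 percentage point)

- percent here means substrate units held: one homo dimer counts as two
- the earlier runs were read with a standard deviation of 1 percentage point
- candidate steps: substrate + free catalyst <-> catalyst intermediate A; catalyst intermediate A -> catalyst intermediate B; reagent + catalyst intermediate B <-> catalyst intermediate C; catalyst intermediate C <-> catalyst intermediate D; catalyst intermediate D -> by-product + catalyst intermediate E; catalyst intermediate E -> free catalyst + target; 2 substrate -> homo dimer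

1. factor on the rate of making target when 5.0% of the substrate are converted if free catalyst is charged twice over
2. factor on the rate when 5.0% of the substrate are converted if free catalyst is charged at 150 mM instead

If you read the substrate fall as second order, the mean substrate fraction over the midnight run is 0.410. Dividing the count by time and by that fraction gives the turnover rate at full substrate, a turnover frequency per catalyst charged: 0.970 min⁻¹. This flask's steady rate at the mark is therefore 0.0129 M min⁻¹.

The first readings give second-order loss constants of 0.304 min⁻¹ (winter) and 0.334 min⁻¹ (midnight). A line through them gives 0.316 min⁻¹ for this flask, 0.352 min⁻¹ at double charge and 0.665 min⁻¹ at 150 mM. The mark then falls at 0.167 min, earlier than the midnight reading of 0% target at 0.667 min, so it lies in the lag, the induction period. Counted at the steady turnover frequency, that time is worth 0.162 of a turnover; this is a reckoning, not a count of the target made by then.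

My weakest link is an assumption: inside the lag, the rate goes as catalyst times time squared. That gives me 1.61 for doubling and 2.41 at 150 mM. The forecast says 1.75 (1.5 to 2) and 3.5 (1.8 to 6.5), higher than mine, on this ground: “5 % conversion arrives at about 0.15 min, deep inside that lag.”

The flask gives 1.72 and 2.26, with 0.00172 M min⁻¹ at 0.160 min.

    substrate + free catalyst ⇌ catalyst intermediate A (K = 0.140 M⁻¹, k = 6.40 M⁻¹ min⁻¹)
    catalyst intermediate A → catalyst intermediate B (k = 18.0 min⁻¹)
    reagent + catalyst intermediate B ⇌ catalyst intermediate C (K = 1.30 M⁻¹, k = 270 M⁻¹ min⁻¹)
    catalyst intermediate C ⇌ catalyst intermediate D (K = 0.460, k = 17.0 min⁻¹)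
    catalyst intermediate D → by-product + catalyst intermediate E (k = 18.0 min⁻¹)
    catalyst intermediate E → free catalyst + target (k = 16.0 min⁻¹)
    2 substrate → homo dimer (k = 0.210 M⁻¹ min⁻¹)

The turnover frequency now replaces the square law with a share: the rate in this flask at the mark is 13.3% of the steady rate reckoned above, and the rate in the flask at 150 mM is 2.81% of the steady rate reckoned the same way. Removing the turning of 2 substrate into homo dimer from this flask has the largest single effect among the simulated runs: the rate at the mark becomes 5.11 times the actual one, a share of 68.0%.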